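If a flask stops short, count what it did in powers of ten. Here are the flasks, the readings and what is asked.

common to all: initiator 2.1 mol%
- Sunday's: substrate 0.40 M; partner 1.2 equiv; temperature 25 °C; the very flask that is asked about, followed so far
- Thursday's: substrate 0.60 M; partner 1.2 equiv; temperature 20 °C; run made earlier
- flask: substrate 0.40 M; partner 1.20 equiv; temperature 25 °C; time 2.5 h

| run | time / min | target / % | substrate / % |
|---|---|---|---|
| Sunday's | 8.00 | 33 | 58 |
| Sunday's | 25.0 | 42 | 39 |
| Sunday's | 40.0 | 43 | 31 |
| Sunday's | 60.0 | 48 | 28 |
| Sunday's | 90.0 | 46 | 28 |
| Thursday's | 1.00 | 4 | 94 |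
| Thursday's | 3.00 | 16 | 85 |
| Thursday's | 6.00 | 25 | 70 |
| Thursday's | 8.00 | 30 | 60 |
| Thursday's | 12.0 | 41 | 50 |

(standard deviation of a reading: 1.5 percentage points)

- south-west: change nothing and wait 5.0 h more
- south-east: at 2.5 h raise the temperature by 10 K, then wait 5.0 h
- east: at 2.5 h add partner, 100 % of the amount charged, then wait 5.0 h
- north-west: at 2.5 h take out 90 % of the by-product then present, then wait 5.0 h

- what is added takes up no volume worth counting
- the numbers in the tables scatter by 1.5 percentage points (one standard deviation)

* target, in percent of the substrate first charged, at 2.5 h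
* which option adds most target ("none" when 2 percentage points or less is all one gets) (south-west / south-east / east / north-west / none)
* target present, in percent of the substrate first charged, after south-west
* target present, in percent of the substrate first charged, after north-west

Start with Sunday's run, since it is the flask you are asked about. Its substrate reads 28 % at 60.0 min and 28 % at 90.0 min, so it has stopped falling with substrate still there. In logarithms that stop comes to 0.553 decades. This is the stall depth, the powers of ten by which [substrate] falls before it stops. The first 8.00 min of Sunday's run gave 0.237 decades of it, so the fall faded on a clock of its own.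

But Thursday's run shows no stop: at 12.0 min its substrate, at 50 %, is still falling. So you cannot read the stop from Thursday's run.

Sunday's run used 34.3 substrate per initiator charged, so it looks like a chain. Suppose the initiator's end stops it, and chains end in pairs. Then the rate goes as the square root of [initiator], and on the same clock so does the stall depth. Your reckoning for 2.5 h is then the mean of the last two target readings, 47.0 %, and waiting adds nothing.

The forecast gives 46.5 % (44 % to 49 %) for now, 46.5 % after south-west, 47 % after north-west, and none as best option, holding that “by 2.5 h the flask is dead”.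

The flask gives 46.8 %, then 46.8 % after south-west and 46.8 % after north-west. At 150 min its substrate stands at 27.9 %, which is 0.554 decades. Initiator is down to 0.00657 % of its charge by 75.0 min. But the best option is south-east, which adds 6.9 percentage points.

    first chain carrier → ended carrier (k = 602 s⁻¹, Ea = 60.0 kJ mol⁻¹)
    substrate + initiating radical → capped initiator + first chain carrier (k = 3.10 × 10⁵ M⁻¹ s⁻¹, Ea = 29.0 kJ mol⁻¹)
    2 second chain carrier → ended chains (k = 1.40 × 10⁹ M⁻¹ s⁻¹, Ea = 10.0 kJ mol⁻¹)
    target ⇌ isomer of the product (K = 0.536, k = 0.00141 s⁻¹, Ea = 83.0 kJ mol⁻¹, ΔH = −35.0 kJ mol⁻¹)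
    partner + first chain carrier → target + second chain carrier (k = 7.31 × 10⁵ M⁻¹ s⁻¹, Ea = 13.0 kJ mol⁻¹)
    substrate + second chain carrier → by-product + first chain carrier (k = 12000 M⁻¹ s⁻¹, Ea = 24.0 kJ mol⁻¹)
    initiator → 2 initiating radical (k = 0.00214 s⁻¹, Ea = 96.0 kJ mol⁻¹)
    (constants at 25 °C)

Now take the same flask with 1.3 mol% of initiator. The square root brings the stall depth to 0.435 decades, so you expect 36.7 % substrate left, and that neighbour holds 38 %. The asked flask kept 64.9 % of its used substrate as target, so you expect 41.1 % target, and the neighbour gives 40.4 %.

(Readings and results were computed from invented constants.)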